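The spiro dihydropyran is disconnected at its CH2–C8 bond and its enol-ether O–C(sp2) bond. This reads C8, the spiro carbon of the nine-membered ring that carries both the pyran oxygen and the pyran CH2, as a former ketone carbon, and the O–C=C–C=O unit shared with the tetramethylcyclohexenedione ring as a vinylogous ester. In one operation an alkylsamarium, made from an enantiopure primary iodide that already holds the isobutyl stereocentre and a methyl vinylogous ester, adds to the C8 ketone of kobusone, and the tertiary alkoxide so formed displaces methoxide to close the pyran. The 4,5-epoxide is then converted into the (Z)-allylic alcohol of inverted C5 configuration.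

Key step: step 7

Remark: caryophyllane numbering is used for the terpenoid part (C1/C9 ring fusion, C4 methyl-bearing carbon, C5 oxygen-bearing carbon, C8 spiro carbon); syncarpic acid 6 and (−)-caryophyllene oxide 13 are taken as purchasable.

Step 1
Reactants: 1 isovaleraldehyde (3-methylbutanal); 2 nitromethane
Product: 5 (E)-4-methyl-1-nitropent-1-ene, via nitro alcohol 3 (not isolated), via mesylate 4 (not isolated)
Conditions: KOt-Bu (5 mol %), THF/t-BuOH, 0 °C; then MsCl, Et3N, CH2Cl2, 0 °C
Reagents that add atoms: none
Why: Henry (nitroaldol) addition followed by mesylation and E1cB elimination should give the conjugated nitroalkene as the thermodynamically preferred E isomer; no stereocentre is carried forward.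

Step 2
Reactants: 6 syncarpic acid (2,2,4,4-tetramethylcyclohexane-1,3,5-trione); 5 (E)-4-methyl-1-nitropent-1-ene
Product: 7 (R)-nitro Michael adduct, 5-hydroxy-2,2,6,6-tetramethyl-4-[(2R)-4-methyl-1-nitropentan-2-yl]cyclohex-4-ene-1,3-dione
Conditions: quinine-derived squaramide 3-{[3,5-bis(trifluoromethyl)phenyl]amino}-4-{[(8α,9S)-6'-methoxycinchonan-9-yl]amino}cyclobut-3-ene-1,2-dione (5 mol %), CH2Cl2, −20 °C
Reagents that add atoms: none
Why: Bifunctional organocatalytic Michael addition of an acidic cyclic 1,3-dicarbonyl enol to a nitroalkene (quinuclidine holds the enolate, the squaramide N–H bonds bind the nitro group), in which the catalyst selects the face of the nitroalkene and should set the isobutyl-bearing centre as R; the quinidine-derived pseudo-enantiomer would be used should the sense prove opposite.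

Step 3
Reactants: 7 (R)-nitro Michael adduct
Product: 8 methyl vinylogous ester, 5-methoxy-2,2,6,6-tetramethyl-4-[(2R)-4-methyl-1-nitropentan-2-yl]cyclohex-4-ene-1,3-dione
Conditions: TMSCHN2, toluene/MeOH, 0 °C
Reagents that add atoms: trimethylsilyldiazomethane, C[Si](C)(C)C=[N+]=[N-]
Why: O-methylation of the acidic enol by the diazoalkane (esterification-type reaction of a vinylogous acid); the two carbonyl groups flanking the substituted ring carbon are constitutionally equivalent, so a single enol ether should form and the stereocentre is not touched.

Step 4
Reactants: 8 methyl vinylogous ester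
Product: 11 primary alcohol 4-[(2R)-1-hydroxy-4-methylpentan-2-yl]-5-methoxy-2,2,6,6-tetramethylcyclohex-4-ene-1,3-dione, via sodium nitronate 9 (not isolated), via aldehyde 10 (not isolated)
Conditions: NaOMe (1.05 equiv), MeOH, 0 °C; O3, CH2Cl2/MeOH, −78 °C (stopped at first excess); then NaBH4, −78 → −40 °C
Reagents that add atoms: ozone, [O-][O+]=O
Why: Nef reaction in its ozonolytic form (the electron-rich nitronate C=N bond is cleaved far faster than the hindered, electron-poor vinylogous ester alkene) followed by borohydride reduction of the aldehyde in the same flask, so that the α-stereocentre is exposed as an aldehyde only briefly at −78 °C and should keep its configuration.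

Step 5
Reactants: 11 primary alcohol
Product: 12 primary iodide 4-[(2R)-1-iodo-4-methylpentan-2-yl]-5-methoxy-2,2,6,6-tetramethylcyclohex-4-ene-1,3-dione
Conditions: PPh3, I2, imidazole, CH2Cl2, 0 °C, dark; used at once
Reagents that add atoms: iodine, II
Why: Appel reaction, an SN2 displacement of the oxyphosphonium group by iodide at the primary carbon, which leaves the adjacent stereocentre untouched; low temperature and immediate use should limit participation of the neighbouring vinylogous ester oxygen.

Step 6
Reactants: 13 (−)-caryophyllene oxide, (1R,4R,5R,9S)-4,5-epoxycaryophyll-8(13)-ene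
Product: 15 kobusone, (1R,4R,5R,9S)-4,5-epoxy-13-norcaryophyllan-8-one, via ozonide 14 (not isolated)
Conditions: O3, CH2Cl2, −78 °C; then Me2S, −78 → 23 °C
Reagents that add atoms: ozone, [O-][O+]=O
Why: Ozonolysis of the only alkene, the exocyclic methylene, with reductive work-up should give the C8 ketone; the epoxide, which masks the endocyclic alkene, and all four stereocentres are unaffected.

Step 7
Reactants: 12 primary iodide; 15 kobusone
Product: 18 spiro-dihydropyran epoxide (8S), via alkylsamarium 16 (not isolated), via samarium alkoxide 17 (not isolated)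
Conditions: 12 and 15 (1.5 equiv) added to SmI2 (2.5 equiv), HMPA (10 equiv), THF, −78 °C; then 23 °C
Reagents that add atoms: none
Why: SmI2–HMPA should reduce the primary C–I bond of 12 by two single-electron transfers to the alkylsamarium 16 (trivalent samarium), which adds to the C8 ketone of 15 and forms the CH2–C8 bond; the tertiary samarium alkoxide 17 then adds to the methoxy-bearing β-carbon of the vinylogous ester and expels methoxide, which forms the O–C(sp2) bond. The closest known reaction types are the samarium Barbier reaction of alkyl iodides with ketones and the spontaneous lactonisation of samarium alkoxides in SmI2 ketone–acrylate couplings, of which this closure is the vinylogous counterpart. The only ring closed is the dihydropyran, by 6-endo-trig addition–elimination. The isobutyl-bearing centre comes unchanged from 12, and the new C8 centre should be set by peripheral attack on the nine-membered ketone in the conformer whose carbonyl oxygen lies on the α face (the side of H-1, away from H-9), which leaves the oxygen α and the new CH2 β, that is 8S. The step needs chemoselectivity at three points: reduction of the iodide must outrun electron transfer to the carbonyl groups (aprotic HMPA medium, in which ketyl formation is reversible and unproductive); the carbanion must choose the C8 ketone over the two carbonyls of 12 (each flanked by a quaternary CMe2 carbon); and the alkoxide must close on the activated sp2 carbon through the six-membered tether before it can open the transannular epoxide.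

Step 8
Reactants: 18 spiro-dihydropyran epoxide
Product: 19 (3Z,5R)-allylic alcohol (5-epi-tomentodione P)
Conditions: 2,2,6,6-tetramethylpiperidine, n-BuLi, then Et2AlCl, toluene, 0 °C [gives Et2Al(TMP), 4 equiv]; 18, 0 °C; aq. potassium sodium tartrate
Reagents that add atoms: none
Why: Aluminium amide-mediated rearrangement of an epoxide to an allylic alcohol (syn β-elimination within the epoxide–aluminium complex), in which the bulky amide should take a proton from C3, the ring carbon cis to the epoxide hydrogen, rather than from the methyl group; the C5–O bond (5R) is retained, the 3,4-alkene should form as the less strained Z isomer of the nine-membered ring, and the carbonyl groups, which carry no α-hydrogen, cannot be enolised.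

Step 9
Reactants: 19 (3Z,5R)-allylic alcohol
Product: 20 (3Z)-enone (C5 ketone)
Conditions: Dess–Martin periodinane (1.3 equiv), CH2Cl2, 23 °C
Reagents that add atoms: none
Why: Dess–Martin oxidation of the secondary allylic alcohol to the conjugated enone under neutral conditions, which erases the C5 centre for inversion and leaves the Z-alkene and the other stereocentres untouched.

Step 10
Reactants: 20 (3Z)-enone
Product: 21 tomentodione P
Conditions: (R)-2-methyl-CBS-oxazaborolidine [(3aR)-1-methyl-3,3-diphenyltetrahydro-1H,3H-pyrrolo[1,2-c][1,3,2]oxazaborole] (20 mol %), catecholborane (1.5 equiv), toluene, −78 °C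
Reagents that add atoms: none
Why: Corey–Bakshi–Shibata reduction, in which the (R)-oxazaborolidine–borane complex should deliver hydride to the enone carbonyl with the alkenyl carbon C4 as the large group and the C6 methylene as the small one, setting 5S by reagent control; the hindered ring ketone and the vinylogous ester should not react at −78 °C.

Compound list
1 | isovaleraldehyde (3-methylbutanal) | CC(C)CC=O | starting material
2 | nitromethane | C[N+](=O)[O-] | starting material
3 | 4-methyl-1-nitropentan-2-ol (racemic, not isolated) | CC(C)CC(O)C[N+](=O)[O-] | intermediate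
4 | 4-methyl-1-nitropentan-2-yl methanesulfonate (racemic, not isolated) | CC(C)CC(OS(C)(=O)=O)C[N+](=O)[O-] | intermediate
5 | (E)-4-methyl-1-nitropent-1-ene | CC(C)C/C=C/[N+](=O)[O-] | intermediate
6 | syncarpic acid, 2,2,4,4-tetramethylcyclohexane-1,3,5-trione (enolised in solution) | CC1(C)C(=O)CC(=O)C(C)(C)C1=O | starting material
7 | 5-hydroxy-2,2,6,6-tetramethyl-4-[(2R)-4-methyl-1-nitropentan-2-yl]cyclohex-4-ene-1,3-dione | [O-][N+](=O)C[C@H](CC(C)C)C1=C(O)C(C)(C)C(=O)C(C)(C)C1=O | intermediate
8 | 5-methoxy-2,2,6,6-tetramethyl-4-[(2R)-4-methyl-1-nitropentan-2-yl]cyclohex-4-ene-1,3-dione | [O-][N+](=O)C[C@H](CC(C)C)C1=C(OC)C(C)(C)C(=O)C(C)(C)C1=O | intermediate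
9 | sodium nitronate of 8 (not isolated) | [Na+].[O-][N+]([O-])=C[C@H](CC(C)C)C1=C(OC)C(C)(C)C(=O)C(C)(C)C1=O | intermediate
10 | (2R)-2-(2-methoxy-3,3,5,5-tetramethyl-4,6-dioxocyclohex-1-en-1-yl)-4-methylpentanal (not isolated) | O=C[C@H](CC(C)C)C1=C(OC)C(C)(C)C(=O)C(C)(C)C1=O | intermediate
11 | 4-[(2R)-1-hydroxy-4-methylpentan-2-yl]-5-methoxy-2,2,6,6-tetramethylcyclohex-4-ene-1,3-dione | OC[C@H](CC(C)C)C1=C(OC)C(C)(C)C(=O)C(C)(C)C1=O | intermediate
12 | 4-[(2R)-1-iodo-4-methylpentan-2-yl]-5-methoxy-2,2,6,6-tetramethylcyclohex-4-ene-1,3-dione | IC[C@H](CC(C)C)C1=C(OC)C(C)(C)C(=O)C(C)(C)C1=O | intermediate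
13 | (−)-caryophyllene oxide, (1R,4R,5R,9S)-4,5-epoxycaryophyll-8(13)-ene | C[C@@]12CC[C@@H]3[C@H](CC3(C)C)C(=C)CC[C@H]1O2 | starting material
14 | secondary ozonide of 13, spiro-1,2,4-trioxolane at C8 (not isolated) | C[C@@]12CC[C@@H]3[C@H](CC3(C)C)C4(CC[C@H]1O2)OCOO4 | intermediate
15 | kobusone, (1R,4R,5R,9S)-4,5-epoxy-13-norcaryophyllan-8-one | C[C@@]12CC[C@@H]3[C@H](CC3(C)C)C(=O)CC[C@H]1O2 | intermediate
16 | alkylsamarium diiodide (trivalent samarium) derived from 12 (not isolated) | I[Sm](I)C[C@H](CC(C)C)C1=C(OC)C(C)(C)C(=O)C(C)(C)C1=O | intermediate
17 | samarium alkoxide (trivalent samarium) of the (8S) tertiary alcohol from addition of 16 to 15 (not isolated) | C[C@@]12CC[C@@H]3[C@H](CC3(C)C)[C@](O[Sm](I)I)(CC[C@H]1O2)C[C@H](CC(C)C)C1=C(OC)C(C)(C)C(=O)C(C)(C)C1=O | intermediate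
18 | spiro-dihydropyran epoxide: (1R,4R,5R,8S,9S)-4,5-epoxy-13-norcaryophyllane whose C8 is C2 of a (4S)-4-isobutyl-6,6,8,8-tetramethyl-3,4-dihydro-2H-chromene-5,7(6H,8H)-dione | C[C@@]12CC[C@@H]3[C@H](CC3(C)C)[C@]4(CC[C@H]1O2)C[C@H](CC(C)C)C1=C(O4)C(C)(C)C(=O)C(C)(C)C1=O | intermediate
19 | 5-epi-tomentodione P, the (3Z,5R)-allylic alcohol | C/C1=C/C[C@@H]2[C@H](CC2(C)C)[C@]2(CC[C@H]1O)C[C@H](CC(C)C)C1=C(O2)C(C)(C)C(=O)C(C)(C)C1=O | intermediate
20 | (3Z)-enone, the C5 ketone of 19 | C/C1=C/C[C@@H]2[C@H](CC2(C)C)[C@]2(CCC1=O)C[C@H](CC(C)C)C1=C(O2)C(C)(C)C(=O)C(C)(C)C1=O | intermediate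
21 | tomentodione P | C/C1=C/C[C@@H]2[C@H](CC2(C)C)[C@]2(CC[C@@H]1O)C[C@H](CC(C)C)C1=C(O2)C(C)(C)C(=O)C(C)(C)C1=O | target

Total step count: 10. Longest linear sequence: 9 steps (steps 1–5, then steps 7–10); the terpenoid branch contributes step 6.

The three steps most likely to fail are step 7, step 8 and step 2, in this order of risk.

The key step, step 7, is the riskiest. Four processes may intervene. Electron transfer from SmI2 may go to the dione and vinylogous ester of 12 instead of to the C–I bond. The alkylsamarium may be protonated through enolisation of the medium-ring ketone instead of adding to it. The C8 alkoxide may open the epoxide across the ring, possibly aided by the Lewis-acidic samarium salts. The facial selectivity at C8 may be poor. The fallback for step 7 sets out from 12 and 15 and replaces the single-electron Barbier mode by a preformed two-electron organometallic, so that no reductant meets the carbonyl partners. Iodide 12 is treated with t-BuLi (2.1 equiv, Et2O/pentane, −100 °C), where iodine–lithium exchange at the primary carbon should outrun addition to the hindered ring carbonyls, to give the primary alkyllithium F1. This is transferred at once onto anhydrous CeCl3 in THF at −78 °C to give the alkylcerium dichloride F2, a weakly basic reagent that adds to enolisable ketones and has a different steric demand. Addition of 15 gives the (8S) cerium alkoxide F3, which should close in the same flask on warming by the same addition–elimination. The fallback comes back to the route at 18.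

In step 8, the amide may abstract a proton from the C4 methyl group and give the exocyclic alkene, or the elimination may pass through the geometry that gives the E-cycloalkene. The fallback for step 8 sets out from 18 and does not depend on the site of proton loss. Cp2TiCl (trivalent titanium, from Cp2TiCl2 and Mn, THF, 23 °C) opens the epoxide homolytically at C4 and, after loss of a β-hydrogen, should give mainly the (5R)-4(12)-exocyclic allylic alcohol F4. Dess–Martin oxidation gives the exo-methylene enone F5, and RhCl3·3H2O in hot ethanol moves the double bond into conjugation within the ring to the thermodynamically preferred (Z)-enone. The fallback comes back to the route at 20.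

In step 2, the hindered, weakly nucleophilic enolate of 6 may add too slowly to the aliphatic nitroalkene, which then oligomerises, or the enantiocontrol may be insufficient. The fallback for step 2 reverses the polarity of the assembly and sets out from 6, 1 and 2. Knoevenagel condensation of 6 with 1 (catalytic piperidinium acetate) generates the highly electrophilic alkylidene trione F6 in situ. Nitromethane 2 is then added to it in a conjugate addition under the same type of bifunctional squaramide catalysis, the catalyst antipode being chosen for the R centre. The fallback comes back to the route at 7.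

Further compounds
F1 | step 7 | primary alkyllithium | [Li]C[C@H](CC(C)C)C1=C(OC)C(C)(C)C(=O)C(C)(C)C1=O
F2 | step 7 | alkylcerium dichloride | Cl[Ce](Cl)C[C@H](CC(C)C)C1=C(OC)C(C)(C)C(=O)C(C)(C)C1=O
F3 | step 7 | (8S) cerium alkoxide | C[C@@]12CC[C@@H]3[C@H](CC3(C)C)[C@](O[Ce](Cl)Cl)(CC[C@H]1O2)C[C@H](CC(C)C)C1=C(OC)C(C)(C)C(=O)C(C)(C)C1=O
F4 | step 8 | (5R)-4(12)-exocyclic allylic alcohol | C=C1CC[C@@H]2[C@H](CC2(C)C)[C@]2(CC[C@H]1O)C[C@H](CC(C)C)C1=C(O2)C(C)(C)C(=O)C(C)(C)C1=O
F5 | step 8 | exo-methylene enone | C=C1CC[C@@H]2[C@H](CC2(C)C)[C@]2(CCC1=O)C[C@H](CC(C)C)C1=C(O2)C(C)(C)C(=O)C(C)(C)C1=O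
F6 | step 2 | alkylidene trione | CC(C)CC=C1C(=O)C(C)(C)C(=O)C(C)(C)C1=O
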